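**Strategy.** The quinone ring is cut across its two C=C bonds, C5=C6 (chromanyl–C=CH) and C2=C3 (MeO–C=C–OMe), which lie para to each other. This leaves two three-carbon pieces, each centred on a carbonyl carbon: C6–C1–C2 is methyl 4-methoxyacetoacetate, and C3–C4–C5 is an acrylate whose β-carbon already carries the (3S)-chroman. One base-mediated Michael–Dieckmann operation joins them at both ends and gives the whole six-membered ring as a 2-methoxy-1,3-dione ester, in which the C1/C2/C3 oxygen triad of the target is latent. Enol etherification with aromatisation, loss of the activating ester and para-oxidation of the resulting phenol (C4=O) finish the quinone.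

Key step: step 6

Assumption: quinone atoms are numbered C1(=O), C2(OMe), C3(OMe), C4(=O), C5(chromanyl), C6(H); the chroman C-3 of the target is S by the CIP rules; 1, 3, 7 and 10 are taken as catalogue compounds.

Step 1
Reactants: 1 2,3,4-trimethoxyphenol
Product: 2 2-hydroxy-3,4,5-trimethoxybenzaldehyde
Conditions: MgCl2, Et3N, (CH2O)n, MeCN, reflux; aq. HCl work-up
Reagents that add atoms: paraformaldehyde (as formaldehyde), C=O
Why: Magnesium-phenoxide-directed ortho-formylation (Casnati–Skattebøl reaction) can only strike C6, the single free position ortho to the hydroxyl (the para position carries OMe), a second formaldehyde taking up the hydride.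

Step 2
Reactants: 2 2-hydroxy-3,4,5-trimethoxybenzaldehyde; 3 acrolein
Product: 4 6,7,8-trimethoxy-2H-chromene-3-carbaldehyde
Conditions: K2CO3, 1,4-dioxane, reflux
Reagents that add atoms: none
Why: Tandem oxa-Michael addition of the phenoxide to acrolein, intramolecular aldol addition to the aryl aldehyde and dehydration is the standard route from salicylaldehydes to 2H-chromene-3-carbaldehydes.

Step 3
Reactants: 4 6,7,8-trimethoxy-2H-chromene-3-carbaldehyde
Product: 5 (6,7,8-trimethoxy-2H-chromen-3-yl)methanol
Conditions: NaBH4, CeCl3·7H2O, MeOH, 0 °C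
Reagents that add atoms: none
Why: Luche reduction delivers hydride 1,2 to the cerium-activated enal carbonyl and leaves the C3=C4 bond in place for the asymmetric step.

Step 4
Reactants: 5 (6,7,8-trimethoxy-2H-chromen-3-yl)methanol
Product: 6 [(3S)-6,7,8-trimethoxychroman-3-yl]methanol
Conditions: [Ir(cod)(tBu-PHOX)]BArF (1 mol %, ligand antipode selected for 3S), H2 (50 bar), CH2Cl2, rt
Reagents that add atoms: none
Why: Iridium N,P-catalysed asymmetric hydrogenation of a trisubstituted aryl alkene that is also an allylic alcohol should add H2 to one enantioface of the geometrically fixed C3=C4 bond and so set C-3, the catalyst antipode being chosen to give 3S.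

Step 5
Reactants: 6 [(3S)-6,7,8-trimethoxychroman-3-yl]methanol; 7 methyl (triphenylphosphoranylidene)acetate
Product: 9 methyl (2E)-3-[(3S)-6,7,8-trimethoxychroman-3-yl]prop-2-enoate, via (3R)-6,7,8-trimethoxychroman-3-carbaldehyde 8 (not isolated)
Conditions: Dess–Martin periodinane, CH2Cl2, 0 °C to rt; then 7 (excess), rt
Reagents that add atoms: none
Why: Dess–Martin oxidation gives the α-branched aldehyde, which is trapped in the same flask by the stabilised ylide (E-selective Wittig reaction) before the labile centre can epimerise; the descriptor is R in 8 only because CHO outranks C-2.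

Step 6
Reactants: 9 methyl (2E)-3-[(3S)-6,7,8-trimethoxychroman-3-yl]prop-2-enoate; 10 methyl 4-methoxy-3-oxobutanoate (methyl 4-methoxyacetoacetate)
Product: 12 methyl 3-methoxy-2,4-dioxo-6-[(3S)-6,7,8-trimethoxychroman-3-yl]cyclohexane-1-carboxylate (diastereomer/enol mixture), via dimethyl 2-(methoxyacetyl)-3-[(3S)-6,7,8-trimethoxychroman-3-yl]pentanedioate 11 (not isolated)
Conditions: NaOMe (1.2 equiv), 10 (1.3 equiv), MeOH, reflux; cold 1 M HCl
Reagents that add atoms: none
Why: Methoxide generates the stabilised C2 enolate of 10, which adds 1,4 to the β-carbon of 9 (first C–C bond, later quinone C6–C5); proton transfer in adduct 11 then gives the enolate at the methoxy-bearing C4, which acylates on the former acrylate ester carbon with loss of methoxide (second C–C bond, later quinone C2–C3). This is the classical Michael–Claisen (Vorländer-type) synthesis of 4-alkoxycarbonylcyclohexane-1,3-diones from acetoacetates and α,β-unsaturated esters, here run with a 4-methoxyacetoacetate. The one ring is closed by a 6-(enolendo)-exo-trig Dieckmann acylation, the only Claisen mode in 11 that does not give a four-membered ring. The new sp3 centres at ring C1, C3 and C6 are uncontrolled and irrelevant because all become sp2 in step 7, and the chroman C-3 centre is not involved once the β-carbon is saturated. The step needs C2 rather than C4 of 10 as the Michael donor, which the large acidity difference between the two sites secures, and it needs conjugate addition to outrun γ-deprotonation of 9, which the excess of ketoester secures by leaving almost no free methoxide. The unfavourable addition equilibrium at the branched β-carbon is drained by formation of the stabilised 1,3-dionate.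

Step 7
Reactants: 12 methyl 3-methoxy-2,4-dioxo-6-[(3S)-6,7,8-trimethoxychroman-3-yl]cyclohexane-1-carboxylate
Product: 14 methyl 2-hydroxy-3,4-dimethoxy-6-[(3S)-6,7,8-trimethoxychroman-3-yl]benzoate, via methyl 3,4-dimethoxy-2-oxo-6-[(3S)-6,7,8-trimethoxychroman-3-yl]cyclohex-3-ene-1-carboxylate 13 (not isolated)
Conditions: HC(OMe)3, TsOH (cat.), MeOH, rt; then I2 (1.05 equiv), 60 °C
Reagents that add atoms: trimethyl orthoformate (methoxy source, exchanging with the solvent), COC(OC)OC
Why: Acid-catalysed enol etherification should occur at the C4 carbonyl, which is remote from the ester, less hindered and leaves C2 as the chelated β-keto ester carbonyl; iodine then halogenates the β-keto ester position and HI is lost across C1–C6 to a dienone that tautomerises to the salicylate (iodine–methanol oxidative aromatisation).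

Step 8
Reactants: 14 methyl 2-hydroxy-3,4-dimethoxy-6-[(3S)-6,7,8-trimethoxychroman-3-yl]benzoate
Product: 16 2,3-dimethoxy-5-[(3S)-6,7,8-trimethoxychroman-3-yl]phenol, via 2-hydroxy-3,4-dimethoxy-6-[(3S)-6,7,8-trimethoxychroman-3-yl]benzoic acid 15 (not isolated)
Conditions: KOH, ethylene glycol/H2O, 120 °C (N2); then aq. HCl, 90 °C
Reagents that add atoms: none
Why: Saponification of the hindered ester followed by protodecarboxylation of the salicylic acid, which is activated for ipso-protonation by its ortho-hydroxyl and para-methoxy groups, removes the activating carbon and frees the future quinone C6 as CH.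

Step 9
Reactants: 16 2,3-dimethoxy-5-[(3S)-6,7,8-trimethoxychroman-3-yl]phenol
Product: 17 abruquinone B
Conditions: (KSO3)2NO (Fremy's salt, 2.5 equiv), KH2PO4 buffer, acetone/H2O, 0 °C to rt
Reagents that add atoms: potassium nitrosodisulfonate (Fremy's salt), [K+].[K+].[O]N(S(=O)(=O)[O-])S(=O)(=O)[O-]
Why: Teuber oxidation: Fremy's radical abstracts the phenolic hydrogen and a second equivalent adds at the free para carbon to give the quinone carbonyl C4, while the fully etherified chroman arene and the C-3 stereocentre are inert to this mild one-electron oxidant at buffered pH.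

**Compound list**

1 | 2,3,4-trimethoxyphenol | COc1ccc(O)c(OC)c1OC | starting material
2 | 2-hydroxy-3,4,5-trimethoxybenzaldehyde | COc1cc(C=O)c(O)c(OC)c1OC | intermediate
3 | acrolein (prop-2-enal) | C=CC=O | starting material
4 | 6,7,8-trimethoxy-2H-chromene-3-carbaldehyde | O=CC1=Cc2cc(OC)c(OC)c(OC)c2OC1 | intermediate
5 | (6,7,8-trimethoxy-2H-chromen-3-yl)methanol | OCC1=Cc2cc(OC)c(OC)c(OC)c2OC1 | intermediate
6 | [(3S)-6,7,8-trimethoxy-3,4-dihydro-2H-chromen-3-yl]methanol | OC[C@H]1COc2c(cc(OC)c(OC)c2OC)C1 | intermediate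
7 | methyl (triphenylphosphoranylidene)acetate | COC(=O)C=P(c1ccccc1)(c1ccccc1)c1ccccc1 | starting material
8 | (3R)-6,7,8-trimethoxy-3,4-dihydro-2H-chromene-3-carbaldehyde (not isolated) | O=C[C@H]1COc2c(cc(OC)c(OC)c2OC)C1 | intermediate
9 | methyl (2E)-3-[(3S)-6,7,8-trimethoxy-3,4-dihydro-2H-chromen-3-yl]prop-2-enoate | COC(=O)/C=C/[C@H]1COc2c(cc(OC)c(OC)c2OC)C1 | intermediate
10 | methyl 4-methoxy-3-oxobutanoate | COCC(=O)CC(=O)OC | starting material
11 | dimethyl 2-(methoxyacetyl)-3-[(3S)-6,7,8-trimethoxy-3,4-dihydro-2H-chromen-3-yl]pentanedioate (chain centres unassigned; not isolated) | COCC(=O)C(C(=O)OC)C(CC(=O)OC)[C@H]1COc2c(cc(OC)c(OC)c2OC)C1 | intermediate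
12 | methyl 3-methoxy-2,4-dioxo-6-[(3S)-6,7,8-trimethoxy-3,4-dihydro-2H-chromen-3-yl]cyclohexane-1-carboxylate (ring centres unassigned) | COC(=O)C1C(=O)C(OC)C(=O)CC1[C@H]2COc3c(cc(OC)c(OC)c3OC)C2 | intermediate
13 | methyl 3,4-dimethoxy-2-oxo-6-[(3S)-6,7,8-trimethoxy-3,4-dihydro-2H-chromen-3-yl]cyclohex-3-ene-1-carboxylate (not isolated) | COC(=O)C1C(=O)C(OC)=C(OC)CC1[C@H]2COc3c(cc(OC)c(OC)c3OC)C2 | intermediate
14 | methyl 2-hydroxy-3,4-dimethoxy-6-[(3S)-6,7,8-trimethoxy-3,4-dihydro-2H-chromen-3-yl]benzoate | COC(=O)c1c(O)c(OC)c(OC)cc1[C@H]2COc3c(cc(OC)c(OC)c3OC)C2 | intermediate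
15 | 2-hydroxy-3,4-dimethoxy-6-[(3S)-6,7,8-trimethoxy-3,4-dihydro-2H-chromen-3-yl]benzoic acid (not isolated) | OC(=O)c1c(O)c(OC)c(OC)cc1[C@H]2COc3c(cc(OC)c(OC)c3OC)C2 | intermediate
16 | 2,3-dimethoxy-5-[(3S)-6,7,8-trimethoxy-3,4-dihydro-2H-chromen-3-yl]phenol | COc1cc(cc(O)c1OC)[C@H]2COc3c(cc(OC)c(OC)c3OC)C2 | intermediate
17 | abruquinone B, 2,3-dimethoxy-5-[(3S)-6,7,8-trimethoxy-3,4-dihydro-2H-chromen-3-yl]cyclohexa-2,5-diene-1,4-dione | COC1=C(OC)C(=O)C([C@H]2COc3c(cc(OC)c(OC)c3OC)C2)=CC1=O | target

**Step count.** Total: 9 steps. Longest linear sequence: 9 steps (1 to 17).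

**Steps most likely to fail**

Step 6 (key step). Conjugate addition at the branched β-carbon may be slow enough for methoxide to remove the γ-hydrogen of 9, which is the chroman C-3 hydrogen. That would erode the configuration or open the chroman by β-elimination of the aryloxide. The fallback builds the ring before the stereocentre exists. It sets out from 4, which is olefinated with 7 (CH2Cl2, rt) to methyl (2E)-3-(6,7,8-trimethoxy-2H-chromen-3-yl)prop-2-enoate F1. The same NaOMe/MeOH annulation with 10 should then pass through dimethyl 2-(methoxyacetyl)-3-(6,7,8-trimethoxy-2H-chromen-3-yl)pentanedioate F2 to methyl 3-methoxy-2,4-dioxo-6-(6,7,8-trimethoxy-2H-chromen-3-yl)cyclohexane-1-carboxylate F3; 1,4-addition is expected because 1,6-addition would break the styrene conjugation. Enol etherification (HC(OMe)3, TsOH, MeOH) gives methyl 3,4-dimethoxy-2-oxo-6-(6,7,8-trimethoxy-2H-chromen-3-yl)cyclohex-3-ene-1-carboxylate F4, which is dehydrogenated with DDQ at 0 °C (iodine is avoided because of the electron-rich alkene) to methyl 2-hydroxy-3,4-dimethoxy-6-(6,7,8-trimethoxy-2H-chromen-3-yl)benzoate F5. Iridium–PHOX-catalysed asymmetric hydrogenation of the isoflav-3-ene double bond of F5 then sets C-3 and returns to the route at 14.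

Step 4. Enantioface discrimination may be weak because C-3 carries two similar CH2–O groups and the hydroxyl does not direct an Ir–N,P catalyst; iridium hydride may also isomerise the allylic alcohol. The fallback uses carboxylate-directed hydrogenation instead. It sets out from 4, which is oxidised (NaClO2, NaH2PO4, 2-methyl-2-butene) to 6,7,8-trimethoxy-2H-chromene-3-carboxylic acid F6. Hydrogenation of this α,β-unsaturated acid with Ru(OAc)2(BINAP)/H2 in MeOH should give (3R)-6,7,8-trimethoxy-3,4-dihydro-2H-chromene-3-carboxylic acid F7, and BH3·THF reduction returns to the route at 6.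

Step 8. Acyl–oxygen cleavage of the di-ortho-substituted, phenoxide-deactivated ester may stall, and the forcing conditions may begin to cleave aryl methyl ethers. The fallback removes the ester while it is still an easily cleaved β-keto ester. It sets out from 12, which is saponified (aq. NaOH, reflux) to 3-methoxy-2,4-dioxo-6-[(3S)-6,7,8-trimethoxychroman-3-yl]cyclohexane-1-carboxylic acid F8; this loses CO2 on acidification and warming to give 2-methoxy-5-[(3S)-6,7,8-trimethoxychroman-3-yl]cyclohexane-1,3-dione F9. Enol etherification (HC(OMe)3, TsOH, MeOH) gives 2,3-dimethoxy-5-[(3S)-6,7,8-trimethoxychroman-3-yl]cyclohex-2-en-1-one F10; either carbonyl leads to the same constitution and the C5 epimers converge. Saegusa–Ito dehydrogenation (LDA, TMSCl, THF, −78 °C; then Pd(OAc)2, MeCN) proceeds through [3,4-dimethoxy-6-[(3S)-6,7,8-trimethoxychroman-3-yl]cyclohexa-1,3-dien-2-yl]oxy-trimethylsilane F11 and returns to the route at 16.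

**Further compounds**

F1 | step 6 | methyl (2E)-3-(6,7,8-trimethoxy-2H-chromen-3-yl)prop-2-enoate | COC(=O)/C=C/C1=Cc2cc(OC)c(OC)c(OC)c2OC1
F2 | step 6 | dimethyl 2-(methoxyacetyl)-3-(6,7,8-trimethoxy-2H-chromen-3-yl)pentanedioate | COCC(=O)C(C(=O)OC)C(CC(=O)OC)C1=Cc2cc(OC)c(OC)c(OC)c2OC1
F3 | step 6 | methyl 3-methoxy-2,4-dioxo-6-(6,7,8-trimethoxy-2H-chromen-3-yl)cyclohexane-1-carboxylate | COC(=O)C1C(=O)C(OC)C(=O)CC1C2=Cc3cc(OC)c(OC)c(OC)c3OC2
F4 | step 6 | methyl 3,4-dimethoxy-2-oxo-6-(6,7,8-trimethoxy-2H-chromen-3-yl)cyclohex-3-ene-1-carboxylate | COC(=O)C1C(=O)C(OC)=C(OC)CC1C2=Cc3cc(OC)c(OC)c(OC)c3OC2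
F5 | step 6 | methyl 2-hydroxy-3,4-dimethoxy-6-(6,7,8-trimethoxy-2H-chromen-3-yl)benzoate | COC(=O)c1c(O)c(OC)c(OC)cc1C2=Cc3cc(OC)c(OC)c(OC)c3OC2
F6 | step 4 | 6,7,8-trimethoxy-2H-chromene-3-carboxylic acid | OC(=O)C1=Cc2cc(OC)c(OC)c(OC)c2OC1
F7 | step 4 | (3R)-6,7,8-trimethoxy-3,4-dihydro-2H-chromene-3-carboxylic acid | OC(=O)[C@H]1COc2c(cc(OC)c(OC)c2OC)C1
F8 | step 8 | 3-methoxy-2,4-dioxo-6-[(3S)-6,7,8-trimethoxy-3,4-dihydro-2H-chromen-3-yl]cyclohexane-1-carboxylic acid | OC(=O)C1C(=O)C(OC)C(=O)CC1[C@H]2COc3c(cc(OC)c(OC)c3OC)C2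
F9 | step 8 | 2-methoxy-5-[(3S)-6,7,8-trimethoxy-3,4-dihydro-2H-chromen-3-yl]cyclohexane-1,3-dione | COC1C(=O)CC(CC1=O)[C@H]2COc3c(cc(OC)c(OC)c3OC)C2
F10 | step 8 | 2,3-dimethoxy-5-[(3S)-6,7,8-trimethoxy-3,4-dihydro-2H-chromen-3-yl]cyclohex-2-en-1-one (C5 epimers) | COC1=C(OC)C(=O)CC(C1)[C@H]2COc3c(cc(OC)c(OC)c3OC)C2
F11 | step 8 | [3,4-dimethoxy-6-[(3S)-6,7,8-trimethoxy-3,4-dihydro-2H-chromen-3-yl]cyclohexa-1,3-dien-2-yl]oxy-trimethylsilane | COC1=C(OC)C(O[Si](C)(C)C)=CC(C1)[C@H]2COc3c(cc(OC)c(OC)c3OC)C2
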